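(All runs stem from a simulated flask from invented constants, noise included.)

Follow the flask in slow motion, from the undissolved charge to the asked time.

| flask | solid substrate | enzyme | remark | time |
|---|---|---|---|---|
| Thursday's | 0.10 M | 15 µM | run made earlier |  |
| flask | 0.10 M | 10 µM |  | 4.0 d |

Thursday's run (percent of the solid substrate charged)

| time / h | target / % | solid substrate / % |
|---|---|---|
| 1.33 | 0.1 | 95.0 |
| 4.00 | 0.3 | 85.6 |
| 6.00 | 0.8 | 78.7 |
| 10.0 | 2.7 | 67.1 |
| 15.0 | 4.7 | 54.8 |
| 20.0 | 6.7 | 43.6 |

(standard deviation of a reading: 0.3 percentage points)

- given per volume of solution although it is solid: solid substrate
- candidate steps: target -> over-reaction product; starting material + enzyme <-> complex; complex <-> enzyme + target; solid substrate <-> starting material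
- at the start none of the solid substrate is in solution
- no earlier run changes the charge of enzyme; that part of a forecast is a guess

* amount of target at 4.0 d, in percent of the solid substrate charged
* the change that raises the amount of target at 4.0 d, in percent of the solid substrate charged most ("none" if none brings more than 2 percentage points) (gamma / theta / eta / none)
* amount of target at 4.0 d, in percent of the solid substrate charged, after theta

- gamma: doubling the amount of enzyme, all else as stated
- theta: doubling the dissolution coefficient of the solid substrate, all else as stated
- eta: doubling the solubility of the solid substrate, all else as stated

At the start nothing is dissolved, and Thursday's target reads just 0.1% at 1.33 h. The solid falls from 95.0% to 43.6% across Thursday's run. We read this as a first-order loss with constant k = 0.0417 h⁻¹, so its time scale is 24.0 h.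

In the middle of Thursday's run, starting material accumulates and target follows it. We assume that target forms at κ times the dissolved amount. Integrating the dissolved fraction over Thursday's run gives an exposure of 6.44 h. Thursday's last target, 6.7%, is good to 0.3 percentage points. We divide it by that exposure and scale to 10 µM of enzyme, which gives κ = 0.00694 h⁻¹. This is the conversion constant, the fraction of dissolved starting material turned into target per hour in this flask. Its proportionality to enzyme is a guess.

At the asked time, our reckoned solid in the flask is 1.82%. In our reckoning k exceeds κ, so conversion is the rate-limiting step of our two. The two steps in series integrate in closed form: target = one minus (κe^(−kt) − ke^(−κt))/(κ − k). We therefore expect 38.8%. Doubling k, which is theta, gives 44.0%, and doubling κ, which is gamma, gives 61.4%, so we choose gamma. We leave eta unreckoned.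

The forecast differs on the amounts. It gives 17%, within 9% to 30%, and 18.5% after theta, within 10% to 33%. Our 38.8% lies above that first range. It also picks gamma: “Enzyme limits the rate, so gamma is best.”

The flask gives 33.8%, 36.1% after theta, and gamma as the best change, worth 12 points.

    target → over-reaction product (k = 8.70 × 10⁻⁷ min⁻¹)
    starting material + enzyme ⇌ complex (K = 5.50 M⁻¹, k = 870 M⁻¹ min⁻¹)
    complex ⇌ enzyme + target (K = 0.190 M, k = 3.20 min⁻¹)
    solid substrate ⇌ starting material, rate k4*(cs4 - [starting material]) while solid is left; crystals form when [starting material] > cs4 (solubility = 0.0990 M, k = 6.70 × 10⁻⁴ min⁻¹)

The flask stands 17 points above the forecast and 5 points below our reckoning. Now take the neighbouring flask, charged with 0.025 M of solid substrate. We hold κ and assume the same starting dissolution rate per volume. In percent of this smaller charge, k becomes 0.167 h⁻¹. The same closed form then gives 46.4%. The neighbouring flask gave 41.7%, which is 4.7 points below that reckoning, with 58% of its charge still there as solid or dissolved substrate.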